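The runs are calculated for substances that don't exist, and the scatter is random.

At each time of reading the flask shows how much starting material is left, and a first-order decay with one time constant would make the logarithm of charge over remainder grow in step with time.

| setting | theta | epsilon | alpha |
|---|---|---|---|
| starting material | 0.600 M | 0.600 M | 0.600 M |
| reagent | 0.900 M | 0.900 M | 2.20 M |
| free catalyst | 0.0600 M | 0.120 M | 0.0600 M |
| time |  |  | 70 min |

| run | time / min | [starting material] / M |
|---|---|---|
| theta run | 14 | 0.5454 |
| theta run | 28 | 0.4736 |
| theta run | 42 | 0.4218 |
| theta run | 56 | 0.3818 |
| theta run | 70 | 0.3609 |
| epsilon run | 14 | 0.4932 |
| epsilon run | 28 | 0.3751 |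
| epsilon run | 42 | 0.2975 |
| epsilon run | 56 | 0.2488 |
| epsilon run | 70 | 0.2139 |

(standard deviation of a reading: 0.002 M)

1. the exponent of [free catalyst] in the starting rate at the charge of the theta run (at the point where two percent of the starting material have become target)
2. starting material in the alpha run at 70 min, as a share of the starting material charged

- Overall: starting material + reagent -> target, with free catalyst as catalyst.
- Constant volume, constant temperature.
- An order is taken over about fifteen percent of the charge, up and down.

Call that logarithm the exposure: ln([starting material] charged / [starting material] left). As long as the loss is proportional to [starting material], it is the time integral of the loss rate constant, even if that constant drifts. In the theta run at 70 min the exposure stands at 0.508.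

The bench rule says that doubled catalyst, the rest of the charge held, doubles the exposure at equal time. The epsilon run, with twice the free catalyst of the theta run, shows 2.05 times the theta exposure at 14 min and 2.03 times at 70 min.

That steady ratio also speaks about reagent. By the overall equation, the theta run is reckoned to hold 0.661 M of reagent at 70 min and the epsilon run 0.514 M, a ratio of 0.778. A rate proportional to [reagent] would have pulled the exposure ratio down toward 1.78, lower than the 2.03 read. This reckoning therefore takes the reagent order as near zero, so the alpha run should repeat the theta exposure and keep 60.2% of its charge.

The rule stops at the exponent asked, which compares the runs at equal composition, not equal time. In the theta run the exposure grows by a factor 2.48 while time grows by 2.00, the mark of an induction period. If exposure goes as [free catalyst] times time to a power p, then the rate at fixed exposure goes as [free catalyst] to the power 1/p. Here p reads 1.31, which gives an exponent of about 0.763.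

The forecast differs from both figures, with 1 and 40%, and says of reagent: “The reagent order is poorly fixed because no run has varied reagent yet.”

The alpha run keeps 58.9% of its starting material at 70 min, and the exponent in free catalyst comes to 0.63. The steps behind the readings are these:

    active catalyst + starting material → loaded catalyst + by-product (0.2598 M⁻¹ min⁻¹)
    loaded catalyst + reagent → target + active catalyst (1.590 M⁻¹ min⁻¹)
    active catalyst → spent catalyst (0.02112 min⁻¹)
    free catalyst → active catalyst (0.1332 min⁻¹)

Where equal target has been made early on, the epsilon run goes 1.5 times as fast as the theta run. The exposure of the alpha run at 70 min is 0.529 against 0.508 for the theta run, a factor of 1.04 on the exposure for a factor of 2.44 in [reagent].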